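If over-reaction product grows from tetra adduct and coupling partner, the share of tetra adduct depends on how many adduct lifetimes pass while partner lasts.

| flask | solid substrate | coupling partner | temperature | remark | time |
|---|---|---|---|---|---|
| south-east | 0.62 M | 1.02 M | 45 °C | run made earlier |  |
| south | 1.4 M | 1.02 M | 80 °C | run made earlier |  |
| eta | 0.93 M | 1.02 M | 80 °C |  | 30 h |
| gamma | 0.93 M | 1.02 M |  | at 110 °C until 10 h, from then on at 50 °C | 30 h |
| zeta | 0.93 M | 1.02 M | 110 °C |  | 30 h |
| beta | 0.93 M | 1.02 M | 50 °C |  | 30 h |

- south-east (time / h: tetra adduct / %, over-reaction product / %): 12.0: 0, 0; 15.0: 0.1, 0; 30.0: 2.0, 0; 50.0: 4.9, 0.2; 96.0: 12.1, 0.1; 144: 15.2, 0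
- south (time / h: tetra adduct / %, over-reaction product / %): 1.50: 0, 0.1; 5.00: 2.9, 0.1; 8.00: 5.4, 0.3; 12.0: 7.9, 1.5; 20.0: 10.8, 1.8; 25.0: 10.6, 2.3

(standard deviation of a reading: 0.3 percentage points)

- the flask that comes out highest in share of tetra adduct in all that became tetra adduct or over-reaction product, or "all alike" when all lie within 1.5 percentage points (eta / gamma / zeta / beta / all alike)
- share of tetra adduct in all that became tetra adduct or over-reaction product, eta
- share of tetra adduct in all that became tetra adduct or over-reaction product, gamma
- share of tetra adduct in all that became tetra adduct or over-reaction product, zeta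
- share of tetra adduct in all that became tetra adduct or over-reaction product, beta

- given per volume of solution although it is solid: solid substrate
- at the start none of the solid substrate is in solution
- what has only dissolved of solid substrate counts as not reacted

I read the adduct lifetime, the mean tetra adduct in the south run divided by the rate at which over-reaction product appears, between 8.00 h and 25.0 h:

τ = 68.0 h

Temperature comes next. I take the rise of c(tetra adduct) in both earlier runs and assume over-reaction scales the same way:

south 0.0100 M h⁻¹, south-east 9.49 × 10⁻⁴ M h⁻¹, factor 10.5

This gives a lifetime of 9.03 h at 110 °C and 512 h at 50 °C.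

Coupling partner is the limiting reagent: the charge gives 1.10 per substrate, and a tetra adduct, going by its name, takes 4. The readings of tetra adduct in the south run stop rising after 20.0 h, so I take that as the window in which partner lasts. If adducts form evenly through a window of n lifetimes, the surviving share is (1 − e⁻ⁿ)/n:

eta: n = 0.294, share 86.6%
beta, window 30 h: n = 0.0586, share 97.1%

The weak link is the window at 110 °C. Shrinking it by the chemical factor would give zeta the count of eta in my reckoning, but I take it that partner binds to dissolved substrate, and I guess that dissolving does not speed up in the same way. So I keep the window: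

zeta: n = 2.21, share 40.2%
gamma, hot for 10 h: n = 1.11, share 60.5%

The forecast names beta, with eta 80%, gamma 40%, zeta 18% and beta 98.5%, lower than mine on zeta and gamma, and says “Higher temperature therefore hurts selectivity.”

The flasks give beta as highest, with eta 82.7%, gamma 36.9%, zeta 37.7% and beta 98.2%.

    starting material + coupling partner → first product (k = 0.0130 L mol⁻¹ min⁻¹, Ea = 89.0 kJ mol⁻¹)
    coupling partner + first product → double product (k = 0.0470 L mol⁻¹ min⁻¹, Ea = 75.0 kJ mol⁻¹)
    coupling partner + double product → triple product (k = 0.0160 L mol⁻¹ min⁻¹, Ea = 86.0 kJ mol⁻¹)
    coupling partner + triple product → tetra adduct (k = 0.0320 L mol⁻¹ min⁻¹, Ea = 90.0 kJ mol⁻¹)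
    solid substrate ⇌ starting material, rate k5*(cs5 - [starting material]) while solid is left; crystals form when [starting material] > cs5 (solubility = 0.470 M, k = 8.90 × 10⁻⁴ min⁻¹)
    coupling partner + tetra adduct → over-reaction product (k = 0.00110 L mol⁻¹ min⁻¹, Ea = 94.0 kJ mol⁻¹)
    (constants at 80 °C)

For gamma I counted 1.11 hot lifetimes and a share of 60.5%, but the flask gives 36.9%, below that; at 10.0 h gamma holds 7.66% tetra adduct and 13.2% over-reaction product, with 6.72% of its partner left. A flask like beta kept at 65 °C takes the same count from the south-run lifetime: 187 h, so 0.161 lifetimes in 30 h and a share of 92.4%. That flask keeps 9.9% of its partner at 30.0 h, holds 13.6% tetra adduct and 0.969% over-reaction product, and ends at a share of 93.4%.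

The numbers in the tables were computed for an exercise, and the scatter is random.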